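**Retrosynthetic overview**

1. Numbering: hydrophthalide half C1 (lactone C=O), C3 (butylidene carbon), C3a=C7a, C4–C7; phthalide half primed (C3' spiro carbon, C8' propyl-bearing carbon). Ring A = cyclohexene, ring B = cyclobutane C6–C7–C3'–C8', ring C = spiro-phthalide, ring D = butenolide.
2. Ring D last: 5-exo-dig lactonisation of a (Z)-2-en-4-ynoic acid; the alkyne comes from Sonogashira coupling of pent-1-yne with the C3a enol triflate of a C3a/C7a β-keto ester.
3. Ring B: C3'–C8' bond by 4-exo-tet alkylation of the ring C (phthalide) enolate on a C8' mesylate; ring C and the C8' carbinol arise together by hydride reduction of a 6,7-cis 1,4-diketone.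
4. Ring A (key step): catalytic enantioselective Diels–Alder reaction forming C4–C5 and C6–C7 from a Knoevenagel-derived 2-silyloxy diene (C4=C3a–C7a=C7, aroyl on C7, ester on C7a) and hex-1-en-3-one (C5=C6–C8'=O). Enabling feature: ring A holds a single alkene, C3a=C7a (shared with ring D), lying between C4 and C7 — a cyclohexene retron in which C3a can be carried as an enol-ether carbon and C6 bears C8', which can be carried as a ketone carbon.
5. Ring order: A (step 4) → C (step 5) → B (step 7) → D (step 12).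

Key step: step 4

Remark: glyoxal 2 is assumed to be usable as the free aldehyde after azeotropic drying of its hydrate; C3' in 8–10 is a mixture of epimers that converges in step 7.

**Step 1**
Reactants: 1 methyl 2-acetylbenzoate
Product: 2 methyl 2-(2-oxoacetyl)benzoate
Conditions: SeO2 (1.1 equiv), 1,4-dioxane/H2O (30:1), 90 °C; then toluene azeotrope
Reagents that add atoms: selenium dioxide, O=[Se]=O
Why: Riley oxidation converts the α-methyl group of the aryl methyl ketone into the glyoxal aldehyde, the benzoate ester being inert to SeO2.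

**Step 2**
Reactants: 2 methyl 2-(2-oxoacetyl)benzoate, 3 tert-butyl 3-oxobutanoate
Product: 4 tert-butyl (2Z)-2-acetyl-4-[2-(methoxycarbonyl)phenyl]-4-oxobut-2-enoate
Conditions: piperidine (5 mol%), AcOH (5 mol%), CH2Cl2, 4 Å molecular sieves, 0 °C → rt
Reagents that add atoms: none
Why: Knoevenagel condensation of the highly electrophilic glyoxal aldehyde with the active methylene of 3 should give the alkylidene acetoacetate, the isomer with the aroyl group cis to the ester (2Z) being expected to prevail as it does for arylidene acetoacetates.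

**Step 3**
Reactants: 4 tert-butyl (2Z)-2-acetyl-4-[2-(methoxycarbonyl)phenyl]-4-oxobut-2-enoate
Product: 5 tert-butyl (2Z)-4-[2-(methoxycarbonyl)phenyl]-4-oxo-2-{1-[(triisopropylsilyl)oxy]ethenyl}but-2-enoate
Conditions: i-Pr3SiOTf (1.2 equiv), Et3N (1.5 equiv), CH2Cl2, −78 → 0 °C; used at once
Reagents that add atoms: triisopropylsilyl trifluoromethanesulfonate, CC(C)[Si](C(C)C)(C(C)C)OS(=O)(=O)C(F)(F)F
Why: Soft enolisation (silyl triflate/amine) of the only enolisable ketone should give the cross-conjugated 2-silyloxy diene with the alkene geometry of step 2 retained, since the aryl ketone has no α-hydrogen.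

**Step 4**
Reactants: 5 tert-butyl (2Z)-4-[2-(methoxycarbonyl)phenyl]-4-oxo-2-{1-[(triisopropylsilyl)oxy]ethenyl}but-2-enoate, 6 hex-1-en-3-one
Product: 7 tert-butyl (5R,6R)-5-butanoyl-6-[2-(methoxycarbonyl)benzoyl]-2-[(triisopropylsilyl)oxy]cyclohex-1-ene-1-carboxylate
Conditions: (S)-3,3-diphenyl-1-(2-methylphenyl)tetrahydro-1H,3H-pyrrolo[1,2-c][1,3,2]oxazaborole (20 mol%), Tf2NH (18 mol%), 6 (3 equiv), CH2Cl2, −78 → −40 °C; Et3N quench at −78 °C
Reagents that add atoms: none
Why: Normal-electron-demand Diels–Alder reaction, concerted but asynchronous (C4–C5 bonding leads, C6–C7 follows), between the 2-silyloxy diene and the vinyl ketone bound to the chiral cationic boron Lewis acid; the closest known type is the oxazaborolidinium-catalysed enantioselective Diels–Alder reaction of 2-silyloxybutadienes with enones. Ring A is closed by an intermolecular suprafacial [4+2] cycloaddition. C6 is set by the catalyst, which shields one enantioface of the coordinated enone so that the diene should add to the Si face of its α-carbon (sense assigned by analogy to related enone cycloadditions). C7 is set relative to C6 by the (2Z) geometry of the diene terminus together with the endo orientation of the butanoyl group, which gives the 6,7-cis adduct. The step needs regio-, endo- and enantioselectivity: the silyloxy group on C3a makes C4 the nucleophilic terminus and pairs it with the enone β-carbon C5, the aroyl group on C7 reinforces the same "ortho" orientation, and the ester on C7a keeps the new C3a=C7a enol ether regiodefined for the later triflate.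

**Step 5**
Reactants: 7 tert-butyl (5R,6R)-5-butanoyl-6-[2-(methoxycarbonyl)benzoyl]-2-[(triisopropylsilyl)oxy]cyclohex-1-ene-1-carboxylate
Product: 9 tert-butyl (5R,6R)-5-[(1S)-1-hydroxybutyl]-6-(3-oxo-1,3-dihydro-2-benzofuran-1-yl)-2-[(triisopropylsilyl)oxy]cyclohex-1-ene-1-carboxylate, via diol methyl ester 8 (not isolated)
Conditions: LiBH(s-Bu)3 (2.5 equiv), THF, −78 → −20 °C; aq. NH4Cl, rt
Reagents that add atoms: none
Why: Hydride reduction of both ketones, in which Felkin–Anh attack at C8' anti to the bulky C7 branch of the C6 stereocentre should give the (S)-carbinol while the benzylic C3' alkoxide closes ring C on the ortho methyl ester (5-exo-trig acyl substitution); the C3' configuration is irrelevant because it is erased in step 7.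

**Step 6**
Reactants: 9 tert-butyl (5R,6R)-5-[(1S)-1-hydroxybutyl]-6-(3-oxo-1,3-dihydro-2-benzofuran-1-yl)-2-[(triisopropylsilyl)oxy]cyclohex-1-ene-1-carboxylate
Product: 10 tert-butyl (5R,6R)-5-[(1S)-1-(methanesulfonyloxy)butyl]-6-(3-oxo-1,3-dihydro-2-benzofuran-1-yl)-2-[(triisopropylsilyl)oxy]cyclohex-1-ene-1-carboxylate
Conditions: MsCl (1.5 equiv), Et3N (2 equiv), CH2Cl2, 0 °C
Reagents that add atoms: methanesulfonyl chloride, CS(=O)(=O)Cl
Why: Standard O-sulfonylation of the secondary alcohol, with retention at C8', turns it into the leaving group for ring closure.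

**Step 7**
Reactants: 10 tert-butyl (5R,6R)-5-[(1S)-1-(methanesulfonyloxy)butyl]-6-(3-oxo-1,3-dihydro-2-benzofuran-1-yl)-2-[(triisopropylsilyl)oxy]cyclohex-1-ene-1-carboxylate
Product: 12 tert-butyl (1R,6S,7R,8R)-3'-oxo-7-propyl-3-[(triisopropylsilyl)oxy]-3'H-spiro[bicyclo[4.2.0]oct-2-ene-8,1'-[2]benzofuran]-2-carboxylate, via potassium phthalide enolate 11 (not isolated)
Conditions: KN(SiMe3)2 (1.2 equiv), THF (0.01 M), −78 → 0 °C
Reagents that add atoms: none
Why: Deprotonation at C3' gives the 2-benzofuran-1-olate 11, which should close ring B by intramolecular 4-exo-tet C-alkylation (SN2 with inversion at C8', placing propyl on the face of ring A) as in cyclobutane syntheses by intramolecular ester-enolate alkylation, while C3' is set by substrate control because the benzo ring takes the face away from ring A and the propyl group.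

**Step 8**
Reactants: 12 tert-butyl (1R,6S,7R,8R)-3'-oxo-7-propyl-3-[(triisopropylsilyl)oxy]-3'H-spiro[bicyclo[4.2.0]oct-2-ene-8,1'-[2]benzofuran]-2-carboxylate
Product: 13 tert-butyl (1R,6S,7R,8R)-3,3'-dioxo-7-propyl-3'H-spiro[bicyclo[4.2.0]octane-8,1'-[2]benzofuran]-2-carboxylate (keto/enol mixture at C2)
Conditions: HF·pyridine, THF, 0 °C
Reagents that add atoms: none
Why: Fluoride-mediated cleavage of the silyl enol ether (a vinylogous silyl carbonate) should release the β-keto ester under non-basic conditions that leave the tert-butyl ester and the lactone untouched.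

**Step 9**
Reactants: 13 tert-butyl (1R,6S,7R,8R)-3,3'-dioxo-7-propyl-3'H-spiro[bicyclo[4.2.0]octane-8,1'-[2]benzofuran]-2-carboxylate
Product: 14 tert-butyl (1R,6S,7R,8R)-3'-oxo-7-propyl-3-[(trifluoromethanesulfonyl)oxy]-3'H-spiro[bicyclo[4.2.0]oct-2-ene-8,1'-[2]benzofuran]-2-carboxylate
Conditions: Tf2O (1.3 equiv), 2,6-di-tert-butyl-4-methylpyridine (1.5 equiv), CH2Cl2, −78 → 0 °C
Reagents that add atoms: trifluoromethanesulfonic anhydride, O=S(=O)(OS(=O)(=O)C(F)(F)F)C(F)(F)F
Why: O-triflation of the ketone with a hindered pyridine base should give the conjugated enol triflate regioselectively (loss of the acidic C7a proton) without building up a free β-keto ester enolate, which could open ring B by retro-Michael cleavage of the C7–C3' bond.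

**Step 10**
Reactants: 14 tert-butyl (1R,6S,7R,8R)-3'-oxo-7-propyl-3-[(trifluoromethanesulfonyl)oxy]-3'H-spiro[bicyclo[4.2.0]oct-2-ene-8,1'-[2]benzofuran]-2-carboxylate, 15 pent-1-yne
Product: 16 tert-butyl (1R,6S,7R,8R)-3'-oxo-3-(pent-1-yn-1-yl)-7-propyl-3'H-spiro[bicyclo[4.2.0]oct-2-ene-8,1'-[2]benzofuran]-2-carboxylate
Conditions: PdCl2(PPh3)2 (5 mol%), CuI (10 mol%), Et3N, THF, rt
Reagents that add atoms: none
Why: Sonogashira coupling (oxidative addition of the vinyl triflate to zerovalent palladium, copper acetylide transmetalation) installs the five carbons of the butylidene unit at C3a.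

**Step 11**
Reactants: 16 tert-butyl (1R,6S,7R,8R)-3'-oxo-3-(pent-1-yn-1-yl)-7-propyl-3'H-spiro[bicyclo[4.2.0]oct-2-ene-8,1'-[2]benzofuran]-2-carboxylate
Product: 17 (1R,6S,7R,8R)-3'-oxo-3-(pent-1-yn-1-yl)-7-propyl-3'H-spiro[bicyclo[4.2.0]oct-2-ene-8,1'-[2]benzofuran]-2-carboxylic acid
Conditions: CF3CO2H/CH2Cl2 (1:4), 0 °C
Reagents that add atoms: none
Why: Acidolysis of the tert-butyl ester with loss of 2-methylpropene frees the carboxylic acid, the spiro-lactone and the alkyne tolerating brief cold exposure to the acid.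

**Step 12**
Reactants: 17 (1R,6S,7R,8R)-3'-oxo-3-(pent-1-yn-1-yl)-7-propyl-3'H-spiro[bicyclo[4.2.0]oct-2-ene-8,1'-[2]benzofuran]-2-carboxylic acid
Product: 18 CNP0248594.2, the (3Z)-3-butylidene-4,5,6,7-tetrahydrophthalide whose C6–C7 bond is cis-fused to the cyclobutane carrying the C8' propyl group and the C3' spiro-phthalide, (6S,7R,3'R,8'R)
Conditions: Ag2CO3 (10 mol%), DMF, rt, dark
Reagents that add atoms: none
Why: Silver carbonate-catalysed 5-exo-dig lactonisation of the (Z)-2-en-4-ynoic acid, by anti addition of the carboxylate across the silver-activated alkyne followed by protodemetalation, should give the (Z)-butylidene butenolide (ring D).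

**Compound list**

1 | methyl 2-acetylbenzoate | COC(=O)c1ccccc1C(C)=O | starting material
2 | methyl 2-(2-oxoacetyl)benzoate | COC(=O)c1ccccc1C(=O)C=O | intermediate
3 | tert-butyl 3-oxobutanoate | CC(=O)CC(=O)OC(C)(C)C | starting material
4 | tert-butyl (2Z)-2-acetyl-4-[2-(methoxycarbonyl)phenyl]-4-oxobut-2-enoate | CC(=O)/C(C(=O)OC(C)(C)C)=C/C(=O)c1ccccc1C(=O)OC | intermediate
5 | tert-butyl (2Z)-4-[2-(methoxycarbonyl)phenyl]-4-oxo-2-{1-[(triisopropylsilyl)oxy]ethenyl}but-2-enoate | C=C(O[Si](C(C)C)(C(C)C)C(C)C)/C(C(=O)OC(C)(C)C)=C/C(=O)c1ccccc1C(=O)OC | intermediate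
6 | hex-1-en-3-one | C=CC(=O)CCC | starting material
7 | tert-butyl (5R,6R)-5-butanoyl-6-[2-(methoxycarbonyl)benzoyl]-2-[(triisopropylsilyl)oxy]cyclohex-1-ene-1-carboxylate (5,6-cis; ring positions 5 and 6 are C6 and C7 of the target) | CC(C)(C)OC(=O)C1=C(O[Si](C(C)C)(C(C)C)C(C)C)CC[C@@H](C(=O)CCC)[C@H]1C(=O)c1ccccc1C(=O)OC | intermediate
8 | tert-butyl (5R,6R)-5-[(1S)-1-hydroxybutyl]-6-{hydroxy[2-(methoxycarbonyl)phenyl]methyl}-2-[(triisopropylsilyl)oxy]cyclohex-1-ene-1-carboxylate (both benzylic epimers) | CC(C)(C)OC(=O)C1=C(O[Si](C(C)C)(C(C)C)C(C)C)CC[C@@H]([C@@H](O)CCC)[C@H]1C(O)c1ccccc1C(=O)OC | intermediate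
9 | tert-butyl (5R,6R)-5-[(1S)-1-hydroxybutyl]-6-(3-oxo-1,3-dihydro-2-benzofuran-1-yl)-2-[(triisopropylsilyl)oxy]cyclohex-1-ene-1-carboxylate (both C3' epimers) | CC(C)(C)OC(=O)C1=C(O[Si](C(C)C)(C(C)C)C(C)C)CC[C@@H]([C@@H](O)CCC)[C@H]1C1OC(=O)c2ccccc12 | intermediate
10 | tert-butyl (5R,6R)-5-[(1S)-1-(methanesulfonyloxy)butyl]-6-(3-oxo-1,3-dihydro-2-benzofuran-1-yl)-2-[(triisopropylsilyl)oxy]cyclohex-1-ene-1-carboxylate (both C3' epimers) | CC(C)(C)OC(=O)C1=C(O[Si](C(C)C)(C(C)C)C(C)C)CC[C@@H]([C@@H](OS(C)(=O)=O)CCC)[C@H]1C1OC(=O)c2ccccc12 | intermediate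
11 | potassium enolate of 10 (3-substituted 2-benzofuran-1-olate) | CC(C)(C)OC(=O)C1=C(O[Si](C(C)C)(C(C)C)C(C)C)CC[C@@H]([C@@H](OS(C)(=O)=O)CCC)[C@H]1C1=C2C=CC=CC2=C([O-])O1.[K+] | intermediate
12 | tert-butyl (1R,6S,7R,8R)-3'-oxo-7-propyl-3-[(triisopropylsilyl)oxy]-3'H-spiro[bicyclo[4.2.0]oct-2-ene-8,1'-[2]benzofuran]-2-carboxylate (cis ring fusion; propyl and lactone oxygen on the face of ring A, benzo ring on the other face) | CC(C)(C)OC(=O)C2=C(O[Si](C(C)C)(C(C)C)C(C)C)CC[C@H]1[C@@H](CCC)[C@@]3(OC(=O)c4ccccc43)[C@@H]21 | intermediate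
13 | tert-butyl (1R,6S,7R,8R)-3,3'-dioxo-7-propyl-3'H-spiro[bicyclo[4.2.0]octane-8,1'-[2]benzofuran]-2-carboxylate (keto/enol mixture at C2) | CC(C)(C)OC(=O)C2C(=O)CC[C@H]1[C@@H](CCC)[C@@]3(OC(=O)c4ccccc43)[C@@H]21 | intermediate
14 | tert-butyl (1R,6S,7R,8R)-3'-oxo-7-propyl-3-[(trifluoromethanesulfonyl)oxy]-3'H-spiro[bicyclo[4.2.0]oct-2-ene-8,1'-[2]benzofuran]-2-carboxylate | CC(C)(C)OC(=O)C2=C(OS(=O)(=O)C(F)(F)F)CC[C@H]1[C@@H](CCC)[C@@]3(OC(=O)c4ccccc43)[C@@H]21 | intermediate
15 | pent-1-yne | CCCC#C | starting material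
16 | tert-butyl (1R,6S,7R,8R)-3'-oxo-3-(pent-1-yn-1-yl)-7-propyl-3'H-spiro[bicyclo[4.2.0]oct-2-ene-8,1'-[2]benzofuran]-2-carboxylate | CC(C)(C)OC(=O)C2=C(C#CCCC)CC[C@H]1[C@@H](CCC)[C@@]3(OC(=O)c4ccccc43)[C@@H]21 | intermediate
17 | (1R,6S,7R,8R)-3'-oxo-3-(pent-1-yn-1-yl)-7-propyl-3'H-spiro[bicyclo[4.2.0]oct-2-ene-8,1'-[2]benzofuran]-2-carboxylic acid | OC(=O)C2=C(C#CCCC)CC[C@H]1[C@@H](CCC)[C@@]3(OC(=O)c4ccccc43)[C@@H]21 | intermediate
18 | CNP0248594.2, (6S,7R,3'R,8'R)-configured (3Z)-3-butylidene-tetrahydrophthalide/spiro-phthalide cyclobutane | CCC/C=C1\OC(=O)C2=C1CC[C@H]1[C@@H](CCC)[C@@]3(OC(=O)c4ccccc43)[C@@H]21 | target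

**Step count**

Total steps: 12. Longest linear sequence: 12 steps (1 → 18).

**Steps most likely to fail**

Step 7 (ring B closure). E2 loss of methanesulfonate (toward C6–H or the propyl chain), or unproductive deprotonation at C4, may outrun the slow and congested 4-exo-tet C-alkylation, which must place the propyl group on the concave face. The fallback sets out from 7 and comes back at 12. Diketone 7 would be treated with SmI2 (THF, −78 °C → rt); the ketyl–carbonyl pinacol cyclisation of the 1,4-diketone, a known entry to cis-cyclobutane-1,2-diols, is expected to place both oxygens on the face of ring A, and the C3' alkoxide lactonises on the methyl ester in the flask to give the hydroxy spiro-phthalide F1. Dehydration of the tertiary C8' alcohol with methyl N-(triethylammoniosulfonyl)carbamate (Burgess reagent, toluene, 60 °C) should give the exocyclic alkylidenecyclobutane F2. Hydrogenation (H2, palladium on carbon, EtOAc) from the convex face, away from ring A, would then deliver H to C8' on that face and leave propyl on the face of ring A, giving 12.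

Step 4 (key cycloaddition). The push–pull diene 5 is itself a Michael acceptor and may self-condense; the boron catalyst may give insufficient enantioface or endo control (the antipodal catalyst is available if the sense of induction is opposite); and the doubly activated C7–H may epimerise and erode the 6,7-cis relation. The fallback sets out from 5 and comes back at 7. Diene 5 would be combined with commercial 3-acryloyl-1,3-oxazolidin-2-one under the Cu(SbF6)2 complex of 2,2'-(propane-2,2-diyl)bis[(4R)-4-tert-butyl-4,5-dihydro-1,3-oxazole] (CH2Cl2, −40 °C), a divalent-copper Lewis acid that binds the imide by two-point chelation, to give the imide adduct F3 (ligand antipode chosen to match the 5R,6R series). LiSEt (THF, 0 °C) would convert F3 into the thioester F4, and Fukuyama coupling of F4 with commercial n-PrZnBr (PdCl2(PPh3)2, toluene/THF, rt) would give ketone 7 without touching the aryl ketone or the esters.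

Step 12 (ring D closure). 6-endo-dig attack of the carboxylate, giving the isomeric 2-pyranone, may compete with the desired 5-exo-dig closure, and the alkene geometry may erode. The fallback sets out from 14 and comes back at 18. Carbonylative Negishi coupling of triflate 14 with commercial n-BuZnBr (CO 1 atm, Pd(PPh3)4, THF, rt → 50 °C) should give the butyl ketone F5. CF3CO2H (CH2Cl2, 0 °C) would free the γ-keto acid F6, in equilibrium with its hydroxy-lactol form. Dehydrative enol-lactonisation (TsOH, toluene, reflux) should then give 18 as the thermodynamically preferred (Z)-isomer, as in the classical preparation of butylidenephthalides from 2-pentanoylbenzoic acids.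

**Further compounds**

F1 | step 7 | tert-butyl 7-hydroxy-3'-oxo-7-propyl-3-[(triisopropylsilyl)oxy]-3'H-spiro[bicyclo[4.2.0]oct-2-ene-8,1'-[2]benzofuran]-2-carboxylate (C8' hydroxyl cis to the lactone oxygen) | CC(C)(C)OC(=O)C2=C(O[Si](C(C)C)(C(C)C)C(C)C)CC[C@H]1[C@@](CCC)(O)[C@@]3(OC(=O)c4ccccc43)[C@@H]21
F2 | step 7 | tert-butyl 3'-oxo-7-propylidene-3-[(triisopropylsilyl)oxy]-3'H-spiro[bicyclo[4.2.0]oct-2-ene-8,1'-[2]benzofuran]-2-carboxylate (alkene geometry not fixed) | CC(C)(C)OC(=O)C2=C(O[Si](C(C)C)(C(C)C)C(C)C)CC[C@H]1C(=CCC)[C@@]3(OC(=O)c4ccccc43)[C@@H]21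
F3 | step 4 | tert-butyl (5R,6R)-6-[2-(methoxycarbonyl)benzoyl]-5-(2-oxo-1,3-oxazolidine-3-carbonyl)-2-[(triisopropylsilyl)oxy]cyclohex-1-ene-1-carboxylate | CC(C)(C)OC(=O)C1=C(O[Si](C(C)C)(C(C)C)C(C)C)CC[C@@H](C(=O)N2CCOC2=O)[C@H]1C(=O)c1ccccc1C(=O)OC
F4 | step 4 | tert-butyl (5R,6R)-5-[(ethylsulfanyl)carbonyl]-6-[2-(methoxycarbonyl)benzoyl]-2-[(triisopropylsilyl)oxy]cyclohex-1-ene-1-carboxylate | CC(C)(C)OC(=O)C1=C(O[Si](C(C)C)(C(C)C)C(C)C)CC[C@@H](C(=O)SCC)[C@H]1C(=O)c1ccccc1C(=O)OC
F5 | step 12 | tert-butyl (1R,6S,7R,8R)-3'-oxo-3-pentanoyl-7-propyl-3'H-spiro[bicyclo[4.2.0]oct-2-ene-8,1'-[2]benzofuran]-2-carboxylate | CC(C)(C)OC(=O)C2=C(C(=O)CCCC)CC[C@H]1[C@@H](CCC)[C@@]3(OC(=O)c4ccccc43)[C@@H]21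
F6 | step 12 | (1R,6S,7R,8R)-3'-oxo-3-pentanoyl-7-propyl-3'H-spiro[bicyclo[4.2.0]oct-2-ene-8,1'-[2]benzofuran]-2-carboxylic acid | OC(=O)C2=C(C(=O)CCCC)CC[C@H]1[C@@H](CCC)[C@@]3(OC(=O)c4ccccc43)[C@@H]21
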